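Retrosynthesis: the coumarin lactone is cut at O1–C2 and C3=C4 (Knoevenagel condensation–lactonisation), which releases an (S)-dihydropyranone acetic ester. C4–C4a is then cut back to an orthoformate carbon, and the benzene ring is cut at C7–C8, C8a–C4a and C6–C7 into a 3,4-disubstituted cyclobutenone and ethoxyacetylene.
Enabling feature: the carbocyclic ring of the coumarin has oxygen on C7 and C8a (1,3-related) with C8–H between them, and carbon substituents on the adjacent C5 and C6. This is the pattern left by a four-carbon vinylketene (C7, C4a, C5, C6) joined to HC≡C–OEt (C8, C8a).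
Forward order: acyclic chain → terminal alkyne → cyclobutenone → benzene ring → temporary isochromene ring that brings in C4 → lactone ring. The dihydropyranone ring is built separately and joined in the last step.
Stereochemistry: both carbinol centres (side-chain C–OH and pyranone C2) are the stereocentre of ethyl (S)-3-hydroxybutanoate. The benzylic centre comes from chelate-controlled anti methylation of its dianion, and no later step breaks a bond at any of the three.

Key step: step 7

Remark: ring atoms carry the numbering of the final coumarin at every stage. TBS = tert-butyl(dimethyl)silyl. Compound 12 is used as the mixture of C4 epimers because that carbon becomes aromatic C6. Compound 22 is the anhydro form of the corresponding lactol/hydroxy-aldehyde and is treated as its synthetic equivalent.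

Step 1
Reactants: 1 ethyl (3S)-3-hydroxybutanoate
Product: 3 ethyl (2S,3S)-3-hydroxy-2-methylbutanoate, via dilithium alkoxide-enolate 2 (not isolated)
Conditions: LiN(i-Pr)2 (2.2 equiv), THF, −78 → −20 °C; MeI, DMPU, −78 → 0 °C
Reagents that add atoms: iodomethane, CI
Why: Fráter–Seebach alkylation, in which the lithium-chelated alkoxide-enolate 2 is methylated on the face away from the C3 methyl group, so the new C2 centre should form anti to the hydroxyl (2S).

Step 2
Reactants: 3 ethyl (2S,3S)-3-hydroxy-2-methylbutanoate
Product: 4 ethyl (2S,3S)-3-(TBS-oxy)-2-methylbutanoate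
Conditions: TBSCl, imidazole, DMF, rt
Reagents that add atoms: tert-butyl(dimethyl)silyl chloride, CC(C)(C)[Si](C)(C)Cl
Why: Imidazole-promoted silylation of a secondary alcohol, giving an ether that tolerates the hydride, organolithium, triflate-buffered and thermal steps that follow.

Step 3
Reactants: 4 ethyl (2S,3S)-3-(TBS-oxy)-2-methylbutanoate
Product: 5 (2S,3S)-3-(TBS-oxy)-2-methylbutanal
Conditions: i-Bu2AlH (1.1 equiv), CH2Cl2, −78 °C; aq. potassium sodium tartrate
Reagents that add atoms: none
Why: Partial ester reduction, in which the aluminium hemiacetal persists at −78 °C and collapses to the aldehyde only on work-up, so over-reduction and α-epimerisation should both be avoided.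

Step 4
Reactants: 5 (2S,3S)-3-(TBS-oxy)-2-methylbutanal
Product: 6 (3R,4S)-1,1-dibromo-4-(TBS-oxy)-3-methylpent-1-ene
Conditions: CBr4, PPh3, CH2Cl2, 0 °C
Reagents that add atoms: carbon tetrabromide, BrC(Br)(Br)Br
Why: First stage of the Corey–Fuchs homologation, a Wittig-type olefination by Ph3P=CBr2 under essentially neutral conditions that leave the neighbouring stereocentre alone (its descriptor changes only because the priorities change).

Step 5
Reactants: 6 (3R,4S)-1,1-dibromo-4-(TBS-oxy)-3-methylpent-1-ene
Product: 8 (3R,4S)-4-(TBS-oxy)-3-methylpent-1-yne, via lithium acetylide 7 (not isolated)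
Conditions: n-BuLi (2.2 equiv), THF, −78 → 0 °C; H2O
Reagents that add atoms: none
Why: Second stage of the Corey–Fuchs homologation, in which bromine–lithium exchange, α-elimination with a Fritsch–Buttenberg–Wiechell 1,2-shift and deprotonation give acetylide 7, which is protonated on work-up.

Step 6
Reactants: 8 (3R,4S)-4-(TBS-oxy)-3-methylpent-1-yne; 9 N,N-dimethylpropanamide
Product: 12 cyclobutenone 3-[(2R,3S)-3-(TBS-oxy)butan-2-yl]-4-methylcyclobut-2-en-1-one (both C4 epimers), via keteniminium triflate 10 (not isolated), via cyclobuteniminium triflate 11 (not isolated)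
Conditions: 9 (1.5 equiv), Tf2O, 2,4,6-collidine, ClCH2CH2Cl, −15 °C → reflux; aq. NaHCO3, rt
Reagents that add atoms: water, O
Why: Keteniminium–alkyne [2+2] cycloaddition (Ghosez type), in which the central carbon of the non-dimerising 10 bonds to the terminal alkyne carbon while charge builds on the substituted one, so closure puts the side chain on C3 and the methyl on C4 before hydrolysis of 11 frees the enone.

Step 7
Reactants: 12 cyclobutenone 3-[(2R,3S)-3-(TBS-oxy)butan-2-yl]-4-methylcyclobut-2-en-1-one; 13 ethoxyacetylene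
Product: 18 phenol 3-[(2R,3S)-3-(TBS-oxy)butan-2-yl]-5-ethoxy-2-methylphenol, via vinylketene 14 (not isolated), via 4-alkenylcyclobutenone 15 (not isolated), via dienylketene 16 (not isolated), via cyclohexadienone 17 (not isolated)
Conditions: 13 (3 equiv, solution in hexanes), toluene, sealed tube, 80 °C; excess 13 vented; 110 °C
Reagents that add atoms: none
Why: At 80 °C 12 opens by a conrotatory four-electron electrocyclic reaction to vinylketene 14, which 13 traps in a [2+2] cycloaddition to give 15; four-electron opening of 15 gives dienylketene 16, which cyclises to 17 and tautomerises to 18. This is the cyclobutenone–heteroalkyne benzannulation (Danheiser benzannulation), established for alkoxy- and siloxyalkynes. The one ring that remains, the benzene ring, is closed at C6–C7 by a thermal disrotatory six-electron electrocyclisation, whereas the four-membered ring of 15 is closed by the ketene [2+2] event and opens again. No lasting stereocentre is formed, because the sp3 ring carbons of 12, 15 and 17 all become aromatic (so both epimers of 12 converge), and the two side-chain centres are spectators under neutral, base-free heating. The step needs a single orientation in the [2+2] event, and the polarity of the ynol ether supplies it: its unsubstituted, nucleophilic carbon bonds to the ketene carbonyl carbon (C7–C8) and its oxygen-bearing carbon to the ketene α-carbon (C8a–C4a), which places OEt meta to the new OH and leaves methyl and side chain adjacent. Both ring openings are reversible, so rotamers unable to cyclise revert and are drained through the irreversible aromatisation, while the excess alkyne limits ketene dimerisation and acylation of the product phenol.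

Step 8
Reactants: 18 phenol 3-[(2R,3S)-3-(TBS-oxy)butan-2-yl]-5-ethoxy-2-methylphenol
Product: 20 triol 5-[(2R,3S)-3-hydroxybutan-2-yl]-4-methylbenzene-1,3-diol, via silyl-protected resorcinol 19 (not isolated)
Conditions: AlCl3, EtSH, CH2Cl2, 0 °C → rt; then 1 M HCl, MeOH, rt
Reagents that add atoms: none
Why: Hard acid–soft nucleophile dealkylation, in which AlCl3 binds the aryl ether oxygen and ethanethiol removes the primary ethyl group by SN2 attack without breaking secondary alkyl C–O bonds, after which acidic methanol cleaves the silyl ether.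

Step 9
Reactants: 20 triol 5-[(2R,3S)-3-hydroxybutan-2-yl]-4-methylbenzene-1,3-diol
Product: 22 quinone methide (3S,4R)-8-hydroxy-3,4,5-trimethyl-3,4-dihydro-6H-isochromen-6-one, via cyclic ethyl acetal 21 (not isolated)
Conditions: HC(OEt)3 (excess), CF3CO2H (cat.), CH2Cl2, 0 °C → rt; then 1 M aq. HCl
Reagents that add atoms: triethyl orthoformate, CCOC(OCC)OCC
Why: Orthoformate formylation–cyclisation (an oxa-Pictet–Spengler-type closure at the formate oxidation level), in which the secondary alcohol exchanges onto the orthoester and the tethered dialkoxycarbenium ion can reach only C4a (para to the C7 hydroxyl, ortho to the C8a hydroxyl), so C8 stays free and loss of ethanol from 21 gives the known type of 6-oxoisochromene quinone methide.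

Step 10
Reactants: 1 ethyl (3S)-3-hydroxybutanoate
Product: 23 (3S)-3-hydroxy-N-methoxy-N-methylbutanamide
Conditions: MeNH(OMe)·HCl, i-PrMgCl, THF, −20 → 0 °C
Reagents that add atoms: N,O-dimethylhydroxylamine hydrochloride, CNOC.Cl
Why: Weinreb amide formation by aminolysis of the ester with the chloromagnesium amide made in the flask, in which the free hydroxyl is merely deprotonated and the stereocentre is untouched.

Step 11
Reactants: 23 (3S)-3-hydroxy-N-methoxy-N-methylbutanamide
Product: 24 (3S)-3-(TBS-oxy)-N-methoxy-N-methylbutanamide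
Conditions: TBSCl, imidazole, DMF, rt
Reagents that add atoms: tert-butyl(dimethyl)silyl chloride, CC(C)(C)[Si](C)(C)Cl
Why: Standard silylation that removes the acidic proton before the dianion step.

Step 12
Reactants: 24 (3S)-3-(TBS-oxy)-N-methoxy-N-methylbutanamide; 25 ethyl acetoacetate
Product: 27 ethyl (7S)-7-(TBS-oxy)-3,5-dioxooctanoate, via dilithium dianion 26 (not isolated)
Conditions: 25, LiN(i-Pr)2 (2 equiv), THF, 0 °C; then 24, −78 → 0 °C
Reagents that add atoms: none
Why: Acylation of a Weiler β-keto ester dianion at its more nucleophilic γ-carbon, in which the chelated tetrahedral adduct of the Weinreb amide survives until work-up, so neither a second addition nor quenching of the dianion by the more acidic product should occur.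

Step 13
Reactants: 27 ethyl (7S)-7-(TBS-oxy)-3,5-dioxooctanoate
Product: 29 ethyl 2-[(2S)-2-methyl-4-oxo-2,3-dihydropyran-6-yl]acetate, via hydroxy diketo ester 28 (not isolated)
Conditions: CF3CO2H, CH2Cl2, H2O (trace), 0 °C → rt
Reagents that add atoms: none
Why: Acidic desilylation followed by cyclodehydration of a δ-hydroxy-β-diketone, the usual entry to 2,3-dihydro-4H-pyran-4-ones, in which the alcohol of 28 adds to the C3 carbonyl (six-membered hemiketal) and water is lost without breaking the C–O bond at the stereocentre, while the competing 2-pyrone lactonisation needs base.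

Step 14
Reactants: 22 quinone methide (3S,4R)-8-hydroxy-3,4,5-trimethyl-3,4-dihydro-6H-isochromen-6-one; 29 ethyl 2-[(2S)-2-methyl-4-oxo-2,3-dihydropyran-6-yl]acetate
Product: 31 7-hydroxy-5-[(2R,3S)-3-hydroxybutan-2-yl]-6-methyl-3-[(2S)-2-methyl-4-oxo-2,3-dihydropyran-6-yl]chromen-2-one (target), via arylidene ester 30 (not isolated)
Conditions: piperidine (0.2 equiv), AcOH (0.2 equiv), EtOH, 60 °C
Reagents that add atoms: none
Why: Knoevenagel condensation–lactonisation as used to make 3-substituted coumarins from salicylaldehydes and activated acetic esters, in which piperidine adds to C1 of 22 and opens the pyran ring to the same o-hydroxyaryl iminium ion the free aldehyde would give, the doubly activated CH2 of 29 condenses to 30, and the ortho phenol closes the lactone with loss of ethanol, freeing the side-chain alcohol and creating no stereocentre.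

Compound list
1 | ethyl (3S)-3-hydroxybutanoate | CCOC(=O)C[C@H](C)O | starting material
2 | dilithium alkoxide-enolate of 1 (enolate O cis to the carbinol carbon, chelated) | CCO/C([O-])=C/[C@H](C)[O-].[Li+].[Li+] | intermediate
3 | ethyl (2S,3S)-3-hydroxy-2-methylbutanoate | CCOC(=O)[C@@H](C)[C@H](C)O | intermediate
4 | ethyl (2S,3S)-3-[tert-butyl(dimethyl)silyl]oxy-2-methylbutanoate | CCOC(=O)[C@@H](C)[C@H](C)O[Si](C)(C)C(C)(C)C | intermediate
5 | (2S,3S)-3-[tert-butyl(dimethyl)silyl]oxy-2-methylbutanal | O=C[C@@H](C)[C@H](C)O[Si](C)(C)C(C)(C)C | intermediate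
6 | tert-butyl-[(2S,3R)-5,5-dibromo-3-methylpent-4-en-2-yl]oxy-dimethylsilane | BrC(Br)=C[C@@H](C)[C@H](C)O[Si](C)(C)C(C)(C)C | intermediate
7 | lithium acetylide of 8 | [Li]C#C[C@@H](C)[C@H](C)O[Si](C)(C)C(C)(C)C | intermediate
8 | tert-butyl-dimethyl-[(2S,3R)-3-methylpent-4-yn-2-yl]oxysilane | C#C[C@@H](C)[C@H](C)O[Si](C)(C)C(C)(C)C | intermediate
9 | N,N-dimethylpropanamide | CCC(=O)N(C)C | starting material
10 | N,N-dimethyl(prop-1-enylidene)ammonium triflate (methylketeniminium salt) | CC=C=[N+](C)C.[O-]S(=O)(=O)C(F)(F)F | intermediate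
11 | N,N-dimethyl iminium triflate of 12 (cyclobuteniminium salt) | CC1C(=[N+](C)C)C=C1[C@@H](C)[C@H](C)O[Si](C)(C)C(C)(C)C.[O-]S(=O)(=O)C(F)(F)F | intermediate
12 | 3-[(2R,3S)-3-[tert-butyl(dimethyl)silyl]oxybutan-2-yl]-4-methylcyclobut-2-en-1-one (C4 epimers) | CC1C(=O)C=C1[C@@H](C)[C@H](C)O[Si](C)(C)C(C)(C)C | intermediate
13 | ethoxyacetylene | C#COCC | starting material
14 | (3E)-3-[(2R,3S)-3-[tert-butyl(dimethyl)silyl]oxybutan-2-yl]penta-1,3-dien-1-one (vinylketene, methyl trans to the ketene CH) | O=C=C/C(=C/C)[C@@H](C)[C@H](C)O[Si](C)(C)C(C)(C)C | intermediate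
15 | 3-ethoxy-4-alkenylcyclobut-2-en-1-one, alkenyl = CH3CH=C[CH(CH3)CH(OTBS)CH3] attached through the substituted carbon, ring C4 unassigned | CCOC1=CC(=O)C1/C(=C/C)[C@@H](C)[C@H](C)O[Si](C)(C)C(C)(C)C | intermediate
16 | 3-ethoxy-5-[(2R,3S)-3-[tert-butyl(dimethyl)silyl]oxybutan-2-yl]hepta-1,3,5-trien-1-one (dienylketene, C2 and C5 cis across C3=C4) | O=C=C/C(OCC)=C\C(=C\C)[C@@H](C)[C@H](C)O[Si](C)(C)C(C)(C)C | intermediate
17 | 3-ethoxy-6-methyl-5-[(2R,3S)-3-[tert-butyl(dimethyl)silyl]oxybutan-2-yl]cyclohexa-2,4-dien-1-one (C6 unassigned) | CCOC1=CC(=O)C(C)C(=C1)[C@@H](C)[C@H](C)O[Si](C)(C)C(C)(C)C | intermediate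
18 | 3-[(2R,3S)-3-[tert-butyl(dimethyl)silyl]oxybutan-2-yl]-5-ethoxy-2-methylphenol | Cc1c(O)cc(OCC)cc1[C@@H](C)[C@H](C)O[Si](C)(C)C(C)(C)C | intermediate
19 | 5-[(2R,3S)-3-[tert-butyl(dimethyl)silyl]oxybutan-2-yl]-4-methylbenzene-1,3-diol | Cc1c(O)cc(O)cc1[C@@H](C)[C@H](C)O[Si](C)(C)C(C)(C)C | intermediate
20 | 5-[(2R,3S)-3-hydroxybutan-2-yl]-4-methylbenzene-1,3-diol | Cc1c(O)cc(O)cc1[C@@H](C)[C@H](C)O | intermediate
21 | (3S,4R)-1-ethoxy-3,4,5-trimethyl-3,4-dihydro-1H-isochromene-6,8-diol (C1 epimers) | Cc1c(O)cc(O)c2c1[C@@H](C)[C@H](C)OC2OCC | intermediate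
22 | (3S,4R)-8-hydroxy-3,4,5-trimethyl-3,4-dihydro-6H-isochromen-6-one (quinone methide) | CC1=C2[C@@H](C)[C@H](C)OC=C2C(O)=CC1=O | intermediate
23 | (3S)-3-hydroxy-N-methoxy-N-methylbutanamide | CON(C)C(=O)C[C@H](C)O | intermediate
24 | (3S)-3-[tert-butyl(dimethyl)silyl]oxy-N-methoxy-N-methylbutanamide | CON(C)C(=O)C[C@H](C)O[Si](C)(C)C(C)(C)C | intermediate
25 | ethyl acetoacetate | CCOC(=O)CC(C)=O | starting material
26 | dilithium dianion of ethyl acetoacetate | C=C([O-])C=C([O-])OCC.[Li+].[Li+] | intermediate
27 | ethyl (7S)-7-[tert-butyl(dimethyl)silyl]oxy-3,5-dioxooctanoate | CCOC(=O)CC(=O)CC(=O)C[C@H](C)O[Si](C)(C)C(C)(C)C | intermediate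
28 | ethyl (7S)-7-hydroxy-3,5-dioxooctanoate | CCOC(=O)CC(=O)CC(=O)C[C@H](C)O | intermediate
29 | ethyl 2-[(2S)-2-methyl-4-oxo-2,3-dihydropyran-6-yl]acetate | CCOC(=O)CC1=CC(=O)C[C@H](C)O1 | intermediate
30 | ethyl (Z)-3-[2,4-dihydroxy-6-[(2R,3S)-3-hydroxybutan-2-yl]-5-methylphenyl]-2-[(2S)-2-methyl-4-oxo-2,3-dihydropyran-6-yl]prop-2-enoate | CCOC(=O)/C(=C\c1c(O)cc(O)c(C)c1[C@@H](C)[C@H](C)O)C1=CC(=O)C[C@H](C)O1 | intermediate
31 | 7-hydroxy-5-[(2R,3S)-3-hydroxybutan-2-yl]-6-methyl-3-[(2S)-2-methyl-4-oxo-2,3-dihydropyran-6-yl]chromen-2-one | Cc1c(O)cc2oc(=O)c(C3=CC(=O)C[C@H](C)O3)cc2c1[C@@H](C)[C@H](C)O | target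

Total step count: 14. Longest linear sequence: 10 (steps 1–9 and 14).

Steps most likely to fail

Step 14. Condensation at a carbon flanked by two ortho substituents may be slow. During long exposure to the amine, the dihydropyranone may open by a retro-oxa-Michael reaction and reclose, which would erode its stereocentre. The fallback closes the pyranone ring last, under acid, and sets out from 27 and 22.
- DBU in toluene should lactonise 27 to 4-hydroxy-6-[(2S)-2-[tert-butyl(dimethyl)silyl]oxypropyl]pyran-2-one F1.
- The strongly nucleophilic C3 of this pyrone condenses with 22 (piperidine, EtOH). The ortho phenol then opens the pyrone by translactonisation, a known outcome for salicylaldehydes and 4-hydroxy-2-pyrones, giving 3-[(5S)-5-[tert-butyl(dimethyl)silyl]oxy-3-oxohexanoyl]-7-hydroxy-5-[(2R,3S)-3-hydroxybutan-2-yl]-6-methylchromen-2-one F2. Its stereocentre is held as a silyl ether and cannot racemise by ring opening.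
- Aqueous CF3CO2H in CH2Cl2 removes the silyl group to give 7-hydroxy-5-[(2R,3S)-3-hydroxybutan-2-yl]-3-[(5S)-5-hydroxy-3-oxohexanoyl]-6-methylchromen-2-one F3. This cyclodehydrates as in step 13, and the route is rejoined at 31.

Step 9. The diethoxycarbenium ion may attack C8 intermolecularly before the alcohol has exchanged onto the orthoester. The electrophilic product may also couple with resorcinol that has not yet reacted. The fallback closes the ring at the lower oxidation level and oxidises afterwards, setting out from 20.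
- Dimethoxymethane and TsOH in CH2Cl2 should give, by an oxa-Pictet–Spengler reaction, (3S,4R)-3,4,5-trimethyl-3,4-dihydro-1H-isochromene-6,8-diol F4. This compound is not an electrophile and cannot couple with 20.
- DDQ in dioxane then abstracts hydride from C1 of the isochromene (benzylic, next to oxygen and para to a hydroxyl), and the route is rejoined at 22.

Step 6. Cycloaddition to the α-branched alkyne may be slow, and the silyl ether may be lost in the triflate medium. Collidine may also deprotonate iminium ion 11 at the γ-position and erode the allylic stereocentre. The fallback is a base-free haloketene route that sets out from 8.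
- Chloro(methyl)ketene F5, generated from 2,2-dichloropropanoyl chloride with Zn–Cu couple in Et2O/DME, should add with the same orientation to give 4-chloro-3-[(2R,3S)-3-[tert-butyl(dimethyl)silyl]oxybutan-2-yl]-4-methylcyclobut-2-en-1-one F6.
- Zinc dust with AcOH and TMEDA in EtOH removes the chlorine, and the route is rejoined at 12.

Further compounds
F1 | step 14 | 4-hydroxy-6-[(2S)-2-[tert-butyl(dimethyl)silyl]oxypropyl]pyran-2-one | O=c1cc(O)cc(C[C@H](C)O[Si](C)(C)C(C)(C)C)o1
F2 | step 14 | 3-[(5S)-5-[tert-butyl(dimethyl)silyl]oxy-3-oxohexanoyl]-7-hydroxy-5-[(2R,3S)-3-hydroxybutan-2-yl]-6-methylchromen-2-one | Cc1c(O)cc2oc(=O)c(C(=O)CC(=O)C[C@H](C)O[Si](C)(C)C(C)(C)C)cc2c1[C@@H](C)[C@H](C)O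
F3 | step 14 | 7-hydroxy-5-[(2R,3S)-3-hydroxybutan-2-yl]-3-[(5S)-5-hydroxy-3-oxohexanoyl]-6-methylchromen-2-one | Cc1c(O)cc2oc(=O)c(C(=O)CC(=O)C[C@H](C)O)cc2c1[C@@H](C)[C@H](C)O
F4 | step 9 | (3S,4R)-3,4,5-trimethyl-3,4-dihydro-1H-isochromene-6,8-diol | Cc1c(O)cc(O)c2c1[C@@H](C)[C@H](C)OC2
F5 | step 6 | chloro(methyl)ketene | CC(Cl)=C=O
F6 | step 6 | 4-chloro-3-[(2R,3S)-3-[tert-butyl(dimethyl)silyl]oxybutan-2-yl]-4-methylcyclobut-2-en-1-one (C4 epimers) | CC1(Cl)C(=O)C=C1[C@@H](C)[C@H](C)O[Si](C)(C)C(C)(C)C
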